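**Retrosynthetic overview**
1. Target ⇐ exocyclic enone methyl enol ether / tert-butyl ester (BCl3 cleaves both) ⇐ 7,18-diol (acetylation, β-elimination) ⇐ bis-epoxide, both oxiranes opened in one Cp2TiCl step.
2. Bis-epoxide ⇐ racemic Δ7 cis-decalin by Shi epoxidation run as a kinetic resolution; absolute configuration enters here.
3. Ring B is closed last: cis-decalin ⇐ Cope rearrangement of a 7-alkenyl bicyclo[2.2.2]oct-5-en-2-one (sets C5, C9, C10).
4. Key operation: saligenin + triene ester with NaIO4, Adler–Becker oxidation then Diels–Alder; the oxirane and the bicyclo[2.2.2]octenone carbocycle form together. Ring A carbons are those of the arene and C18 is its CH2OH carbon.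
5. Triene ester ⇐ but-2-yne (syn-diboration, double vinylation, hydroboration/Suzuki with the E-enol triflate of tert-butyl acetoacetate); saligenin ⇐ 2-methoxy-5-methylphenol + CH2O.

Numbering and descriptors: clerodane numbering is used for the decalins and for the same atoms in their precursors (ring A: C1–C5, C10; ring B: C5–C10; C11–C16 on C9; C17 on C8; C18 on C4; C19 on C5; C20 on C9). β is the face of the C5 methyl, so the target has 10β-H, 7β-OAc, 8α-CH3, 9α-CH3 and C11 β.

Assumptions: the spiroepoxydienone, its Diels–Alder adduct and the Cope product are racemic and are drawn as the enantiomer that leads to the target. The dienophile is taken to add on the face of the oxirane oxygen (that centre is erased later, so either outcome serves). By the spiro transition-state model the L-series (ent) Shi ketone is taken as matched to the needed enantiomer.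

**Step 1**
Reactants: 1 2-methoxy-5-methylphenol
Product: 3 2-(hydroxymethyl)-6-methoxy-3-methylphenol, via benzodioxaborinine 2 (not isolated)
Conditions: PhB(OH)2, (CH2O)n, EtCO2H (cat.), toluene, reflux, Dean–Stark; then propane-1,3-diol, THF, rt
Reagents that add atoms: formaldehyde (as paraformaldehyde), C=O; phenylboronic acid, OB(O)c1ccccc1 (stays in 2 only)
Why: Nagata ortho-hydroxymethylation, in which the aryl boronate delivers formaldehyde to the only free ortho position and diol exchange then frees the saligenin.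

**Step 2**
Reactants: 4 but-2-yne
Product: 5 (2Z)-2,3-bis(4,4,5,5-tetramethyl-1,3,2-dioxaborolan-2-yl)but-2-ene
Conditions: B2pin2, Pt(PPh3)4 (3 mol %), DMF, 80 °C, sealed tube
Reagents that add atoms: bis(pinacolato)diboron, CC1(C)OB(OC1(C)C)B1OC(C)(C)C(C)(C)O1
Why: Platinum-catalysed syn-diboration of the alkyne (Miyaura diboration) fixes the cis relation that becomes the Z tetrasubstituted alkene C8=C9.

**Step 3**
Reactants: 5 (2Z)-2,3-bis(pinacolboryl)but-2-ene; 6 bromoethene
Product: 7 (3Z)-3,4-dimethylhexa-1,3,5-triene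
Conditions: bromoethene (2.5 equiv, 1 M in THF), Pd(PPh3)4 (5 mol %), aq. KOH, dioxane, 65 °C, sealed
Reagents that add atoms: none
Why: Double Suzuki–Miyaura coupling proceeds with retention of alkene geometry and gives the symmetric Z-triene, which is handled well below the temperature of its 6π electrocyclisation.

**Step 4**
Reactants: 8 tert-butyl 3-oxobutanoate
Product: 9 tert-butyl (2E)-3-[(trifluoromethanesulfonyl)oxy]but-2-enoate
Conditions: Tf2O, aq. Me4NOH, hexanes, 5 °C
Reagents that add atoms: trifluoromethanesulfonic anhydride, O=S(=O)(OS(=O)(=O)C(F)(F)F)C(F)(F)F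
Why: Enol triflation of the β-keto ester through the non-chelated tetramethylammonium enolate gives the E-triflate (OTf trans to the ester).

**Step 5**
Reactants: 7 (3Z)-3,4-dimethylhexa-1,3,5-triene; 9 tert-butyl (2E)-3-[(trifluoromethanesulfonyl)oxy]but-2-enoate
Product: 11 tert-butyl (2E,6Z)-3,6,7-trimethylnona-2,6,8-trienoate, via alkylborane 10 (not isolated)
Conditions: 9-BBN, THF, 0 °C to rt (7 in 2.5-fold excess); then 9, Pd(dppf)Cl2 (5 mol %), AsPh3, aq. K3PO4, DMF, rt
Reagents that add atoms: 9-borabicyclo[3.3.1]nonane, B1C2CCCC1CCC2 (stays in 10 only)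
Why: Anti-Markovnikov hydroboration of one of the two equivalent vinyl groups followed by B-alkyl Suzuki–Miyaura coupling with retention at the E-triflate gives the 13E enoate and leaves the Z-diene untouched.

**Step 6**
Reactants: 3 2-(hydroxymethyl)-6-methoxy-3-methylphenol; 11 tert-butyl (2E,6Z)-3,6,7-trimethylnona-2,6,8-trienoate
Product: 13 rac-7-alkenyl-1-methoxy-4-methyl-3-spiro-oxiranyl-bicyclo[2.2.2]oct-5-en-2-one (full description in the list), via spiroepoxydienone 12 (not isolated)
Conditions: NaIO4 (2.2 equiv), 3 (2 equiv per 11), MeCN/H2O, 0 °C, then 40 °C, 24 h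
Reagents that add atoms: none
Why: Adler–Becker oxidation closes the oxirane of 12 and its diene is trapped in an inverse-electron-demand Diels–Alder reaction by the terminal vinyl group of 11 (CH2 to the methyl-bearing C5, substituted carbon to C2 by the ortho rule, side chain endo), so the oxirane and the bicyclo[2.2.2]octenone ring form in one operation and the C5 quaternary centre is set.

**Step 7**
Reactants: 13 rac-Diels–Alder adduct
Product: 14 rac-tert-butyl (13E)-4α,18-epoxy-2-methoxy-3-oxocleroda-1,7,13-trien-15-oate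
Conditions: mesitylene, BHT (cat.), 165 °C, sealed tube
Reagents that add atoms: none
Why: Cope rearrangement of the 1,5-diene C9=C8–C7–C2–C1=C10 through the boat geometry imposed by the bicycle forms C9–C10 on the face that carries C6 (cis-fused ring B, 10β-H), the Z alkene geometry places C11 β and CH3-20 α, and the breaking C2–C7 bond is weakened by the captodative C2 (OMe, C=O) and by strain release.

**Step 8**
Reactants: 14 rac-tert-butyl (13E)-4α,18-epoxy-2-methoxy-3-oxocleroda-1,7,13-trien-15-oate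
Product: 15 tert-butyl (13E)-4α,18:7β,8β-diepoxy-2-methoxy-3-oxocleroda-1,13-dien-15-oate
Conditions: ent-Shi ketone (1,2:4,5-di-O-isopropylidene-L-erythro-hexo-2,3-diulo-2,6-pyranose, 30 mol %), KHSO5 (as 2KHSO5·KHSO4·K2SO4, 0.6 equiv), K2CO3, Bu4NHSO4, MeCN/CH2(OMe)2/aq. Na2B4O7 buffer, 0 °C, stopped near 50 % conversion
Reagents that add atoms: potassium peroxymonosulfate KHSO5, [K+].[O-]S(=O)(=O)OO
Why: Shi asymmetric epoxidation used as a kinetic resolution, in which the dioxirane attacks the only electron-rich alkene (C7=C8) from the open β face (the α face is blocked by axial C4 and CH3-20) and only the enantiomer whose β face matches the catalyst reacts fast, leaving ent-14 behind.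

**Step 9**
Reactants: 15 tert-butyl (13E)-4α,18:7β,8β-diepoxy-2-methoxy-3-oxocleroda-1,13-dien-15-oate
Product: 16 tert-butyl (13E)-7β,18-dihydroxy-2-methoxy-3-oxocleroda-1,13-dien-15-oate (C4 epimers)
Conditions: Cp2TiCl2 (5 equiv), Zn dust, THF; cyclohexa-1,4-diene (10 equiv), rt; aq. NaH2PO4
Reagents that add atoms: none
Why: Nugent–RajanBabu reductive epoxide opening, in which Cp2TiCl cleaves the epoxy ketone at C4–O (the titanium enolate masks the enone) and the 7,8-epoxide at the tertiary C8–O bond, and the C8 radical takes hydrogen axially from the open β face to give 7β-OH and 8α-CH3.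

**Step 10**
Reactants: 16 tert-butyl (13E)-7β,18-dihydroxy-2-methoxy-3-oxocleroda-1,13-dien-15-oate
Product: 18 tert-butyl (13E)-7β-acetoxy-2-methoxy-3-oxocleroda-1,4(18),13-trien-15-oate, via diacetate 17 (not isolated)
Conditions: Ac2O, pyridine, DMAP, CH2Cl2, 0 °C to rt; then DBU, rt
Reagents that add atoms: acetic anhydride, CC(=O)OC(C)=O
Why: Acetylation of both hydroxyls is followed by E1cB elimination of the β-acetoxy ketone, which gives the exocyclic enone from either C4 epimer while the C7 acetate, having no acidifying carbonyl, stays.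

**Step 11**
Reactants: 18 tert-butyl (13E)-7β-acetoxy-2-methoxy-3-oxocleroda-1,4(18),13-trien-15-oate
Product: 19 (13E)-7β-acetoxy-2-hydroxy-3-oxocleroda-1,4(18),13-trien-15-oic acid (CNP0192653.1)
Conditions: BCl3 (5 equiv), CH2Cl2, −78 to 0 °C; aq. NaHCO3, then pH 3
Reagents that add atoms: none
Why: Lewis-acid dealkylation, in which BCl3 chelated between the C3 carbonyl and the C2 methoxy oxygen cleaves O–CH3 (as for methoxy groups next to carbonyls) and ionises the tert-butyl ester, and hydrolysis frees the diosphenol and the acid without touching the secondary acetate.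

**Compound list**
1 | 2-methoxy-5-methylphenol | COc1ccc(C)cc1O | starting material
2 | 8-methoxy-5-methyl-2-phenyl-4H-1,3,2-benzodioxaborinine | COc1ccc(C)c2COB(c3ccccc3)Oc12 | intermediate
3 | 2-(hydroxymethyl)-6-methoxy-3-methylphenol | COc1ccc(C)c(CO)c1O | intermediate
4 | but-2-yne | CC#CC | starting material
5 | (2Z)-2,3-bis(4,4,5,5-tetramethyl-1,3,2-dioxaborolan-2-yl)but-2-ene | C/C(B1OC(C)(C)C(C)(C)O1)=C(\C)B1OC(C)(C)C(C)(C)O1 | intermediate
6 | bromoethene | C=CBr | starting material
7 | (3Z)-3,4-dimethylhexa-1,3,5-triene | C=C/C(C)=C(C)\C=C | intermediate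
8 | tert-butyl 3-oxobutanoate | CC(=O)CC(=O)OC(C)(C)C | starting material
9 | tert-butyl (2E)-3-[(trifluoromethanesulfonyl)oxy]but-2-enoate | C/C(OS(=O)(=O)C(F)(F)F)=C\C(=O)OC(C)(C)C | intermediate
10 | 9-[(3Z)-3,4-dimethylhexa-3,5-dien-1-yl]-9-borabicyclo[3.3.1]nonane | C=C/C(C)=C(C)\CCB1C2CCCC1CCC2 | intermediate
11 | tert-butyl (2E,6Z)-3,6,7-trimethylnona-2,6,8-trienoate | C=C/C(C)=C(C)\CC/C(C)=C/C(=O)OC(C)(C)C | intermediate
12 | rac-5-methoxy-8-methyl-1-oxaspiro[2.5]octa-5,7-dien-4-one (enantiomer leading to 19 shown) | COC1=CC=C(C)[C@@]2(CO2)C1=O | intermediate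
13 | rac-tert-butyl (2E,6Z)-3,6-dimethyl-7-(bicyclic)octa-2,6-dienoate, the bicycle being bicyclo[2.2.2]oct-5-en-2-one with 1-OMe, 4-CH3, C3 spiro-fused to an oxirane (O syn to the C7–C8 bridge) and the chain on C7 endo (syn to C5=C6); enantiomer leading to 19 shown | CO[C@]12C=C[C@](C)(C[C@@H]1/C(C)=C(C)\CC/C(C)=C/C(=O)OC(C)(C)C)[C@@]1(CO1)C2=O | intermediate
14 | rac-tert-butyl (13E)-4α,18-epoxy-2-methoxy-3-oxocleroda-1,7,13-trien-15-oate (cis-fused, 10β-H, 20-CH3 α; enantiomer leading to 19 shown) | C1O[C@@]13C(=O)C(OC)=C[C@@H]2[C@@](C)(CC/C(C)=C/C(=O)OC(C)(C)C)C(C)=CC[C@]32C | intermediate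
15 | tert-butyl (13E)-4α,18:7β,8β-diepoxy-2-methoxy-3-oxocleroda-1,13-dien-15-oate | C1O[C@@]13C(=O)C(OC)=C[C@@H]2[C@@](C)(CC/C(C)=C/C(=O)OC(C)(C)C)[C@@]4(C)O[C@H]4C[C@]32C | intermediate
16 | tert-butyl (13E)-7β,18-dihydroxy-2-methoxy-3-oxocleroda-1,13-dien-15-oate (8α-CH3; C4 epimers, centre left open) | OCC1C(=O)C(OC)=C[C@@H]2[C@@](C)(CC/C(C)=C/C(=O)OC(C)(C)C)[C@H](C)[C@@H](O)C[C@]12C | intermediate
17 | tert-butyl (13E)-7β,18-diacetoxy-2-methoxy-3-oxocleroda-1,13-dien-15-oate (C4 epimers) | CC(=O)OCC1C(=O)C(OC)=C[C@@H]2[C@@](C)(CC/C(C)=C/C(=O)OC(C)(C)C)[C@H](C)[C@@H](OC(C)=O)C[C@]12C | intermediate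
18 | tert-butyl (13E)-7β-acetoxy-2-methoxy-3-oxocleroda-1,4(18),13-trien-15-oate | C=C1C(=O)C(OC)=C[C@@H]2[C@@](C)(CC/C(C)=C/C(=O)OC(C)(C)C)[C@H](C)[C@@H](OC(C)=O)C[C@]12C | intermediate
19 | (13E)-7β-acetoxy-2-hydroxy-3-oxocleroda-1,4(18),13-trien-15-oic acid (CNP0192653.1) | C=C1C(=O)C(O)=C[C@@H]2[C@@](C)(CC/C(C)=C/C(=O)O)[C@H](C)[C@@H](OC(C)=O)C[C@]12C | target

Total steps: 11. Longest linear sequence: 9 steps (4 → 5 → 7 → 11 → 13 → 14 → 15 → 16 → 18 → 19).

**Steps most likely to fail**

First, step 7. The Cope rearrangement must build the C9 quaternary centre through a boat transition state with a fully substituted alkene terminus, and retro-Diels–Alder loss of the dienone may compete. The fallback makes the bridgehead oxygen the trigger of an anionic oxy-Cope rearrangement; it sets out from 1 and comes back at 14. Casiraghi formylation (MgCl2, Et3N, (CH2O)n) gives 2-hydroxy-3-methoxy-6-methylbenzaldehyde F1. BBr3 gives 2,3-dihydroxy-6-methylbenzaldehyde F2. TIPSCl/imidazole silylates the non-chelated hydroxyl to give 2-hydroxy-6-methyl-3-[(triisopropylsilyl)oxy]benzaldehyde F3, and NaBH4 gives 2-(hydroxymethyl)-3-methyl-6-[(triisopropylsilyl)oxy]phenol F4. NaIO4 in the presence of 11 then gives, through rac-8-methyl-5-[(triisopropylsilyl)oxy]-1-oxaspiro[2.5]octa-5,7-dien-4-one F5, the bridgehead silyl ether analogue of 13 F6. TBAF (THF, −78 to 0 °C) frees the C2 alkoxide, which rearranges below room temperature to rac-tert-butyl (13E)-4α,18-epoxy-2-hydroxy-3-oxocleroda-1,7,13-trien-15-oate F7. Me2SO4/K2CO3 methylates the enol oxygen and returns 14.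

Second, step 8. The selectivity factor of the kinetic resolution on this hindered alkene is unknown, and the matched catalyst enantiomer is predicted only by the model. The fallback is a classical resolution; it sets out from 14 and comes back at 19. Racemic 14 is epoxidised with mCPBA (same β face) and the racemate is carried through steps 9 to 11. The racemic acid is then crystallised as the 1-phenylethanaminium salt of 19 F8 (which amine enantiomer gives the less soluble salt must be found by trial), and acidification returns 19.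

Third, step 9. One reagent has to open two different epoxides, the C8 hydrogen must arrive from the β face, and the C8 radical can instead lose hydrogen to give an allylic alcohol. The fallback separates the two events and sets C8 by equilibration; it sets out from 15 and comes back at 17. SmI2 (THF/MeOH, −78 °C) opens only the epoxy ketone and gives tert-butyl (13E)-7β,8β-epoxy-18-hydroxy-2-methoxy-3-oxocleroda-1,13-dien-15-oate F9. LiClO4-promoted Meinwald rearrangement (hydride shift, then equilibration of C8 to 8α-CH3) gives tert-butyl (13E)-18-hydroxy-2-methoxy-3,7-dioxocleroda-1,13-dien-15-oate F10. NaBH4 at −78 °C reduces the saturated ketone from the open β face to tert-butyl (13E)-7α,18-dihydroxy-2-methoxy-3-oxocleroda-1,13-dien-15-oate F11. A Mitsunobu reaction with AcOH (PPh3, DIAD) acetylates the primary alcohol and inverts C7, giving 17.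

**Further compounds**
F1 | step 7 | 2-hydroxy-3-methoxy-6-methylbenzaldehyde | COc1ccc(C)c(C=O)c1O
F2 | step 7 | 2,3-dihydroxy-6-methylbenzaldehyde | Cc1ccc(O)c(O)c1C=O
F3 | step 7 | 2-hydroxy-6-methyl-3-[(triisopropylsilyl)oxy]benzaldehyde | CC(C)[Si](Oc1ccc(C)c(C=O)c1O)(C(C)C)C(C)C
F4 | step 7 | 2-(hydroxymethyl)-3-methyl-6-[(triisopropylsilyl)oxy]phenol | CC(C)[Si](Oc1ccc(C)c(CO)c1O)(C(C)C)C(C)C
F5 | step 7 | rac-8-methyl-5-[(triisopropylsilyl)oxy]-1-oxaspiro[2.5]octa-5,7-dien-4-one | CC(C)[Si](OC1=CC=C(C)[C@@]2(CO2)C1=O)(C(C)C)C(C)C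
F6 | step 7 | bridgehead silyl ether analogue of 13 (1-OSi(iPr)3 in place of 1-OMe, racemic) | CC(C)[Si](O[C@]12C=C[C@](C)(C[C@@H]1/C(C)=C(C)\CC/C(C)=C/C(=O)OC(C)(C)C)[C@@]1(CO1)C2=O)(C(C)C)C(C)C
F7 | step 7 | rac-tert-butyl (13E)-4α,18-epoxy-2-hydroxy-3-oxocleroda-1,7,13-trien-15-oate | C1O[C@@]13C(=O)C(O)=C[C@@H]2[C@@](C)(CC/C(C)=C/C(=O)OC(C)(C)C)C(C)=CC[C@]32C
F8 | step 8 | 1-phenylethanaminium salt of 19 (one amine enantiomer, its stereochemistry not shown) | C=C1C(=O)C(O)=C[C@@H]2[C@@](C)(CC/C(C)=C/C(=O)[O-])[C@H](C)[C@@H](OC(C)=O)C[C@]12C.CC([NH3+])c1ccccc1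
F9 | step 9 | tert-butyl (13E)-7β,8β-epoxy-18-hydroxy-2-methoxy-3-oxocleroda-1,13-dien-15-oate (C4 epimers) | OCC1C(=O)C(OC)=C[C@@H]2[C@@](C)(CC/C(C)=C/C(=O)OC(C)(C)C)[C@@]3(C)O[C@H]3C[C@]12C
F10 | step 9 | tert-butyl (13E)-18-hydroxy-2-methoxy-3,7-dioxocleroda-1,13-dien-15-oate (8α-CH3, C4 epimers) | OCC1C(=O)C(OC)=C[C@@H]2[C@@](C)(CC/C(C)=C/C(=O)OC(C)(C)C)[C@H](C)C(=O)C[C@]12C
F11 | step 9 | tert-butyl (13E)-7α,18-dihydroxy-2-methoxy-3-oxocleroda-1,13-dien-15-oate (C4 epimers) | OCC1C(=O)C(OC)=C[C@@H]2[C@@](C)(CC/C(C)=C/C(=O)OC(C)(C)C)[C@H](C)[C@H](O)C[C@]12C
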